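**Retrosynthetic overview**
1. Ring C is made last. Its aldol bond (C1–C5 of the cyclopentenone) is opened to a cis-enedione, which is a 5-alkyl-4-methoxyfuran-2-carboxylate after singlet-oxygen oxidation. The furan is joined by B-alkyl Suzuki coupling to a vinyl group made from the C2 ester.
2. The plan rests on ring A of the decalin (C4a–C5–C6–C7–C8–C8a): with its quaternary C4a(CH3) next to C5 it is a masked 2-methylphenol (C5 = C–OH, C4a = methyl-bearing ortho carbon). C5–O later becomes C5(CH3)=C6 through the enol triflate, and C8a–H comes from hydrogenation.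
3. Key disconnection C4–C4a: ring B is closed by C-alkylation of the phenoxide at C4a with the bromoethyl arm (C3–C4) on C2, which dearomatises ring A. The same arm can also reach the para carbon C8 through a six-membered transition state, so C8 (and C6) carry bromine as removable blocking groups.
4. The open precursor already holds C1 and C2. C1 comes from a rhodium-catalysed asymmetric conjugate addition of the arylboronic acid to a crotonate; C2 comes from two enolate alkylations (MeI, then 2-bromoethyl triflate anti to the aryl group).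
5. Ring order: A (bought as the arene) → B (step 6) → C (step 16).

Key step: step 6

Remark: the decalin is numbered as a naphthalene (C1 = CH–CH3, C2 = quaternary carbon with the side chain, C4a = angular methyl carbon, C5 = oxygenated carbon of ring A, C8a = ring-fusion CH) and ring C as a cyclopent-2-ene-1-carboxylate; 2-bromoethyl triflate is taken as a purchased reagent; the BINAP enantiomer in step 1 follows the usual facial model for (E)-enoates and would be exchanged for its mirror image if that model did not hold here.

**Step 1**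
Reactants: 1 (3-methoxy-2-methylphenyl)boronic acid; 2 isopropyl (E)-but-2-enoate
Product: 3 isopropyl (3S)-3-(3-methoxy-2-methylphenyl)butanoate
Conditions: Rh(acac)(C2H4)2 (3 mol %), (R)-BINAP (4.5 mol %), 1 (2.5 equiv), dioxane/H2O 10:1, 100 °C
Reagents that add atoms: none
Why: Hayashi–Miyaura rhodium-catalysed asymmetric 1,4-addition of an arylboronic acid to an (E)-enoate; the aryl–rhodium–(R)-BINAP species should add to the si face of C3 (re face of C2), which sets the benzylic centre (the later C1) as S, and the isopropyl ester is used because selectivity in this reaction rises with ester size.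

**Step 2**
Reactants: 3 isopropyl (3S)-3-(3-methoxy-2-methylphenyl)butanoate
Product: 5 isopropyl (3S)-3-(3-methoxy-2-methylphenyl)-2-methylbutanoate as a mixture of C2 epimers, via lithium enolate 4 (not isolated)
Conditions: LiN(iPr)2 (1.1 equiv), THF, −78 °C; MeI, −78 → 0 °C
Reagents that add atoms: iodomethane, CI
Why: Ester enolate alkylation; the new C2 centre is formed as an epimer mixture on purpose, because it is made planar again in step 3.

**Step 3**
Reactants: 5 isopropyl (3S)-3-(3-methoxy-2-methylphenyl)-2-methylbutanoate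
Product: 7 isopropyl (2S)-4-bromo-2-[(1R)-1-(3-methoxy-2-methylphenyl)ethyl]-2-methylbutanoate, via lithium enolate 6 (not isolated)
Conditions: LiN(iPr)2 (1.2 equiv), THF, −78 → −30 °C; BrCH2CH2OTf (1.3 equiv), −78 °C
Reagents that add atoms: 2-bromoethyl trifluoromethanesulfonate, BrCCOS(=O)(=O)C(F)(F)F
Why: Alkylation of a lithium ester enolate with a primary alkyl triflate, in which the triflate reacts far faster than the bromide that is kept as the later leaving group; the quaternary centre (later C2) is set by 1,2-induction, since allylic 1,3-strain holds the C1–H bond in the enolate plane, the ortho-substituted aryl group shields one face and the electrophile should enter anti to it, giving the (2S) epimer in which the C1 methyl and the ester carbon lie on the same side of the future ring B (the minor epimer is removed by chromatography).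

**Step 4**
Reactants: 7 isopropyl (2S)-4-bromo-2-[(1R)-1-(3-methoxy-2-methylphenyl)ethyl]-2-methylbutanoate
Product: 8 isopropyl (2S)-4-bromo-2-[(1R)-1-(3-hydroxy-2-methylphenyl)ethyl]-2-methylbutanoate
Conditions: BBr3 (1.5 equiv), CH2Cl2, −78 → 0 °C; aq. NaHCO3
Reagents that add atoms: none
Why: Lewis-acid cleavage of the aryl methyl ether by BBr3 at low temperature, where the hindered isopropyl ester and the primary bromide should be left alone; no stereocentre is touched.

**Step 5**
Reactants: 8 isopropyl (2S)-4-bromo-2-[(1R)-1-(3-hydroxy-2-methylphenyl)ethyl]-2-methylbutanoate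
Product: 9 isopropyl (2S)-4-bromo-2-[(1S)-1-(4,6-dibromo-3-hydroxy-2-methylphenyl)ethyl]-2-methylbutanoate
Conditions: NBS (2.05 equiv), MeCN, 0 °C → rt
Reagents that add atoms: N-bromosuccinimide, O=C1CCC(=O)N1Br
Why: Electrophilic bromination of a phenol fills every free ortho and para position, so both C6 and, decisive for step 6, the para carbon C8 next to the side chain should carry bromine whatever the order of attack (the descriptor at C1 changes only because the priorities change).

**Step 6**
Reactants: 9 isopropyl (2S)-4-bromo-2-[(1S)-1-(4,6-dibromo-3-hydroxy-2-methylphenyl)ethyl]-2-methylbutanoate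
Product: 11 isopropyl (1S,2S,4aS)-6,8-dibromo-1,2,4a-trimethyl-5-oxo-1,2,3,4,4a,5-hexahydronaphthalene-2-carboxylate, via potassium phenoxide 10 (not isolated)
Conditions: KOtBu (1.0 equiv), toluene/t-BuOH 10:1, 0.005 M, 80 °C
Reagents that add atoms: none
Why: KOtBu deprotonates the phenol (no excess base remains for E2), and the ambident phenoxide 10 attacks the primary bromide through its methyl-bearing ortho carbon C4a in an intramolecular SN2 reaction, which forms the C4–C4a bond and gives a cyclohexa-2,4-dienone that cannot re-aromatise because C4a is quaternary; the closest known reaction type is the base-mediated intramolecular alkylative dearomatisation of phenols. Ring B closes in the 6-exo-tet mode. The new stereocentre C4a is controlled by C1: allylic 1,3-strain with the C8 bromine keeps the C1–H bond in the arene plane, the C1 methyl stands perpendicular to it, and the arm C2–C3–C4 reaches C4a from the opposite face, so that the C1 and C4a methyl groups end syn. The step needs C4a to win over the para carbon C8, which the same arm can also reach through a six-membered transition state and which, if it carried hydrogen, would simply give the re-aromatised tetralin, and over oxygen. The bromine atoms placed on C8 and C6 in step 5 close this path, since attack on a bromine-bearing carbon is electronically and sterically disfavoured and cannot end in re-aromatisation by proton loss, while the potassium ion held at the oxygen next to C4a assists departure of bromide at that carbon. O-alkylation within the molecule would need an eight-membered ring, and high dilution in a weakly polar, hydrogen-bonding medium holds back intermolecular ether formation.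

**Step 7**
Reactants: 11 isopropyl (1S,2S,4aS)-6,8-dibromo-1,2,4a-trimethyl-5-oxo-1,2,3,4,4a,5-hexahydronaphthalene-2-carboxylate
Product: 12 isopropyl (1R,2S,4aS,8aS)-1,2,4a-trimethyl-5-oxodecahydronaphthalene-2-carboxylate
Conditions: H2 (4 atm), 10% Pd/C, Et3N (3 equiv), EtOAc, rt
Reagents that add atoms: none
Why: Heterogeneous hydrogenation with hydrogenolysis of both vinylic C–Br bonds (Et3N takes up HBr); H2 should add to C8=C8a from the α face, away from the β-axial methyl groups on the flanking carbons C4a and C1, which sets C8a–H trans to the angular methyl, and the raised pressure favours addition over double-bond migration.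

**Step 8**
Reactants: 12 isopropyl (1R,2S,4aS,8aS)-1,2,4a-trimethyl-5-oxodecahydronaphthalene-2-carboxylate
Product: 14 isopropyl (1R,2S,4aS,8aS)-1,2,4a-trimethyl-5-(trifluoromethylsulfonyloxy)-1,2,3,4,4a,7,8,8a-octahydronaphthalene-2-carboxylate, via potassium enolate 13 (not isolated)
Conditions: KN(SiMe3)2, THF, −78 °C; PhNTf2, −78 → 0 °C
Reagents that add atoms: N-phenylbis(trifluoromethanesulfonimide), O=S(=O)(N(c1ccccc1)S(=O)(=O)C(F)(F)F)C(F)(F)F
Why: The ketone can enolise only towards C6 because C4a is quaternary, so deprotonation and O-triflation give the C5=C6 enol triflate regiospecifically (the ester has no α-hydrogen).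

**Step 9**
Reactants: 14 isopropyl (1R,2S,4aS,8aS)-1,2,4a-trimethyl-5-(trifluoromethylsulfonyloxy)-1,2,3,4,4a,7,8,8a-octahydronaphthalene-2-carboxylate
Product: 15 isopropyl (1R,2S,4aS,8aS)-1,2,4a,5-tetramethyl-1,2,3,4,4a,7,8,8a-octahydronaphthalene-2-carboxylate
Conditions: Me2CuLi (from CuI + 2 MeLi), Et2O/THF, −20 → 0 °C
Reagents that add atoms: lithium dimethylcuprate, [Li+].C[Cu-]C
Why: Coupling of an enol triflate with a Gilman cuprate (McMurry–Scott reaction) replaces OTf by methyl and leaves the double bond at C5=C6; the hindered ester is inert at this temperature.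

**Step 10**
Reactants: 15 isopropyl (1R,2S,4aS,8aS)-1,2,4a,5-tetramethyl-1,2,3,4,4a,7,8,8a-octahydronaphthalene-2-carboxylate
Product: 16 [(1R,2S,4aS,8aS)-1,2,4a,5-tetramethyl-1,2,3,4,4a,7,8,8a-octahydronaphthalen-2-yl]methanol
Conditions: LiAlH4, THF, 0 °C → reflux
Reagents that add atoms: none
Why: Hydride reduction of the hindered ester to the neopentyl alcohol; the trisubstituted alkene is not touched.

**Step 11**
Reactants: 16 [(1R,2S,4aS,8aS)-1,2,4a,5-tetramethyl-1,2,3,4,4a,7,8,8a-octahydronaphthalen-2-yl]methanol
Product: 17 (1R,2S,4aS,8aS)-1,2,4a,5-tetramethyl-1,2,3,4,4a,7,8,8a-octahydronaphthalene-2-carbaldehyde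
Conditions: Dess–Martin periodinane, NaHCO3, CH2Cl2, rt
Reagents that add atoms: none
Why: Dess–Martin oxidation of a primary alcohol to the aldehyde, which has no α-hydrogen and cannot epimerise.

**Step 12**
Reactants: 17 (1R,2S,4aS,8aS)-1,2,4a,5-tetramethyl-1,2,3,4,4a,7,8,8a-octahydronaphthalene-2-carbaldehyde
Product: 18 (1R,2R,4aS,8aS)-2-ethenyl-1,2,4a,5-tetramethyl-1,2,3,4,4a,7,8,8a-octahydronaphthalene
Conditions: Ph3PCH3Br, KOtBu, THF, 0 °C → rt
Reagents that add atoms: methyltriphenylphosphonium bromide, C[P+](c1ccccc1)(c1ccccc1)c1ccccc1.[Br-]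
Why: Wittig methylenation; the unstabilised ylide adds even to hindered non-enolisable aldehydes and turns CHO into the vinyl group that supplies the CH2–CH2 link to ring C.

**Step 13**
Reactants: 19 methyl 4-bromofuran-2-carboxylate
Product: 20 methyl 4-methoxyfuran-2-carboxylate
Conditions: NaOMe, CuBr (10 mol %), MeOH/DMF, 100 °C
Reagents that add atoms: sodium methoxide, [Na+].[O-]C
Why: Copper-catalysed Ullmann-type methoxylation of a heteroaryl bromide; the ester stays a methyl ester under NaOMe/MeOH.

**Step 14**
Reactants: 20 methyl 4-methoxyfuran-2-carboxylate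
Product: 21 methyl 5-bromo-4-methoxyfuran-2-carboxylate
Conditions: NBS (1.0 equiv), DMF, 0 °C
Reagents that add atoms: N-bromosuccinimide, O=C1CCC(=O)N1Br
Why: Electrophilic bromination of the furan at its only free α-position C5, which is activated by the ring oxygen and the adjacent methoxy group.

**Step 15**
Reactants: 18 (1R,2R,4aS,8aS)-2-ethenyl-1,2,4a,5-tetramethyl-1,2,3,4,4a,7,8,8a-octahydronaphthalene; 21 methyl 5-bromo-4-methoxyfuran-2-carboxylate
Product: 23 methyl 4-methoxy-5-{2-[(1R,2R,4aS,8aS)-1,2,4a,5-tetramethyl-1,2,3,4,4a,7,8,8a-octahydronaphthalen-2-yl]ethyl}furan-2-carboxylate, via alkylborane 22 (not isolated)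
Conditions: 9-BBN, THF, rt → 50 °C; then 21, Pd(dppf)Cl2 (5 mol %), aq. K3PO4, DMF, 50 °C
Reagents that add atoms: none
Why: Anti-Markovnikov hydroboration of the monosubstituted alkene with 9-BBN (the hindered trisubstituted C5=C6 alkene should not react) followed by B-alkyl Suzuki–Miyaura coupling with the 2-bromofuran forms the C(sp3)–C(sp2) bond; no stereocentre is involved.

**Step 16**
Reactants: 23 methyl 4-methoxy-5-{2-[(1R,2R,4aS,8aS)-1,2,4a,5-tetramethyl-1,2,3,4,4a,7,8,8a-octahydronaphthalen-2-yl]ethyl}furan-2-carboxylate
Product: 26 dysidenone B = methyl (1R,5S)-1-hydroxy-3-methoxy-4-oxo-5-{[(1R,2R,4aS,8aS)-1,2,4a,5-tetramethyl-1,2,3,4,4a,7,8,8a-octahydronaphthalen-2-yl]methyl}cyclopent-2-ene-1-carboxylate, via endoperoxide 24 (not isolated), via enedione 25 (not isolated)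
Conditions: O2, hν (visible), tetraphenylporphyrin (cat.), CH2Cl2, −78 °C; Me2S, −78 → 0 °C; Et3N (0.2 equiv), 0 °C
Reagents that add atoms: dioxygen, O=O
Why: [4+2] cycloaddition of singlet oxygen to the furan, reduction of the endoperoxide by Me2S to the cis-enedione and base-mediated intramolecular aldol addition of the CH2 next to the ketone to the α-keto ester carbonyl is the known one-pot route from 2-alkylfurans to 4-hydroxycyclopent-2-enones; both new stereocentres (C1 and C5 of ring C) arise in the aldol, C5 stays epimerisable and the remote decalin gives no facial bias, so 26 is expected together with its ring C diastereomers, from which it is separated by preparative HPLC while the others are returned to 25 with base and closed again.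

**Compound list**
1 | (3-methoxy-2-methylphenyl)boronic acid | COc1cccc(B(O)O)c1C | starting material
2 | isopropyl (E)-but-2-enoate | C/C=C/C(=O)OC(C)C | starting material
3 | isopropyl (3S)-3-(3-methoxy-2-methylphenyl)butanoate | Cc1c(OC)cccc1[C@@H](C)CC(=O)OC(C)C | intermediate
4 | lithium enolate of 3 (not isolated) | Cc1c(OC)cccc1[C@@H](C)C=C(O[Li])OC(C)C | intermediate
5 | isopropyl (3S)-3-(3-methoxy-2-methylphenyl)-2-methylbutanoate, C2 epimers | Cc1c(OC)cccc1[C@@H](C)C(C)C(=O)OC(C)C | intermediate
6 | lithium enolate of 5 (not isolated) | Cc1c(OC)cccc1[C@@H](C)C(C)=C(O[Li])OC(C)C | intermediate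
7 | isopropyl (2S)-4-bromo-2-[(1R)-1-(3-methoxy-2-methylphenyl)ethyl]-2-methylbutanoate | Cc1c(OC)cccc1[C@@H](C)[C@@](C)(C(=O)OC(C)C)CCBr | intermediate
8 | isopropyl (2S)-4-bromo-2-[(1R)-1-(3-hydroxy-2-methylphenyl)ethyl]-2-methylbutanoate | Cc1c(O)cccc1[C@@H](C)[C@@](C)(C(=O)OC(C)C)CCBr | intermediate
9 | isopropyl (2S)-4-bromo-2-[(1S)-1-(4,6-dibromo-3-hydroxy-2-methylphenyl)ethyl]-2-methylbutanoate | Cc1c(O)c(Br)cc(Br)c1[C@@H](C)[C@@](C)(C(=O)OC(C)C)CCBr | intermediate
10 | potassium phenoxide of 9 (not isolated) | Cc1c([O-])c(Br)cc(Br)c1[C@@H](C)[C@@](C)(C(=O)OC(C)C)CCBr.[K+] | intermediate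
11 | isopropyl (1S,2S,4aS)-6,8-dibromo-1,2,4a-trimethyl-5-oxo-1,2,3,4,4a,5-hexahydronaphthalene-2-carboxylate | CC(C)OC(=O)[C@@]1(C)CC[C@]2(C)C(=O)C(Br)=CC(Br)=C2[C@H]1C | intermediate
12 | isopropyl (1R,2S,4aS,8aS)-1,2,4a-trimethyl-5-oxodecahydronaphthalene-2-carboxylate | CC(C)OC(=O)[C@@]1(C)CC[C@]2(C)C(=O)CCC[C@H]2[C@H]1C | intermediate
13 | potassium enolate of 12, C5=C6 (not isolated) | CC(C)OC(=O)[C@@]1(C)CC[C@]2(C)C([O-])=CCC[C@H]2[C@H]1C.[K+] | intermediate
14 | isopropyl (1R,2S,4aS,8aS)-1,2,4a-trimethyl-5-(trifluoromethylsulfonyloxy)-1,2,3,4,4a,7,8,8a-octahydronaphthalene-2-carboxylate | CC(C)OC(=O)[C@@]1(C)CC[C@]2(C)C(OS(=O)(=O)C(F)(F)F)=CCC[C@H]2[C@H]1C | intermediate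
15 | isopropyl (1R,2S,4aS,8aS)-1,2,4a,5-tetramethyl-1,2,3,4,4a,7,8,8a-octahydronaphthalene-2-carboxylate | CC(C)OC(=O)[C@@]1(C)CC[C@]2(C)C(C)=CCC[C@H]2[C@H]1C | intermediate
16 | [(1R,2S,4aS,8aS)-1,2,4a,5-tetramethyl-1,2,3,4,4a,7,8,8a-octahydronaphthalen-2-yl]methanol | OC[C@@]1(C)CC[C@]2(C)C(C)=CCC[C@H]2[C@H]1C | intermediate
17 | (1R,2S,4aS,8aS)-1,2,4a,5-tetramethyl-1,2,3,4,4a,7,8,8a-octahydronaphthalene-2-carbaldehyde | O=C[C@@]1(C)CC[C@]2(C)C(C)=CCC[C@H]2[C@H]1C | intermediate
18 | (1R,2R,4aS,8aS)-2-ethenyl-1,2,4a,5-tetramethyl-1,2,3,4,4a,7,8,8a-octahydronaphthalene | C=C[C@@]1(C)CC[C@]2(C)C(C)=CCC[C@H]2[C@H]1C | intermediate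
19 | methyl 4-bromofuran-2-carboxylate | COC(=O)c1cc(Br)co1 | starting material
20 | methyl 4-methoxyfuran-2-carboxylate | COC(=O)c1cc(OC)co1 | intermediate
21 | methyl 5-bromo-4-methoxyfuran-2-carboxylate | COC(=O)c1cc(OC)c(Br)o1 | intermediate
22 | 9-(2-decalinylethyl)-9-borabicyclo[3.3.1]nonane from 18, boron on the terminal carbon (not isolated) | C(C[C@@]1(C)CC[C@]2(C)C(C)=CCC[C@H]2[C@H]1C)B1C2CCCC1CCC2 | intermediate
23 | methyl 4-methoxy-5-{2-[(1R,2R,4aS,8aS)-1,2,4a,5-tetramethyl-1,2,3,4,4a,7,8,8a-octahydronaphthalen-2-yl]ethyl}furan-2-carboxylate | COC(=O)c1cc(OC)c(CC[C@@]2(C)CC[C@]3(C)C(C)=CCC[C@H]3[C@H]2C)o1 | intermediate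
24 | 2,5-endoperoxide of furan 23, a 2,3,7-trioxabicyclo[2.2.1]hept-5-ene (not isolated) | COC(=O)C12C=C(OC)C(CC[C@@]3(C)CC[C@]4(C)C(C)=CCC[C@H]4[C@H]3C)(OO1)O2 | intermediate
25 | methyl (3E)-4-methoxy-2,5-dioxo-7-[(1R,2R,4aS,8aS)-1,2,4a,5-tetramethyl-1,2,3,4,4a,7,8,8a-octahydronaphthalen-2-yl]hept-3-enoate, carbonyl groups cis (not isolated) | COC(=O)C(=O)/C=C(/OC)C(=O)CC[C@@]1(C)CC[C@]2(C)C(C)=CCC[C@H]2[C@H]1C | intermediate
26 | dysidenone B, methyl (1R,5S)-1-hydroxy-3-methoxy-4-oxo-5-{[(1R,2R,4aS,8aS)-1,2,4a,5-tetramethyl-1,2,3,4,4a,7,8,8a-octahydronaphthalen-2-yl]methyl}cyclopent-2-ene-1-carboxylate | COC(=O)[C@@]1(O)C=C(OC)C(=O)[C@H]1C[C@@]1(C)CC[C@]2(C)C(C)=CCC[C@H]2[C@H]1C | target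

**Step count**
Total: 16 steps. Longest linear sequence: 14 steps (steps 1–12, 15, 16); steps 13–14 make the furan fragment.

**Steps most likely to fail**

Step 6. The ring may close at the wrong atom: ipso attack on the brominated para carbon C8 followed by loss of bromine and re-aromatisation to a tetralin, intermolecular O-alkylation to ethers, or E2 loss of HBr from the arm.

Step 16. Ring C may close without facial or relative bias, since the aldol is reversible and the decalin is remote, so the target would be one of several C1/C5 diastereomers; singlet oxygen may also attack the C5=C6 alkene of the decalin in an ene reaction. The fallback replaces the photo-oxygenation cascade by a two-stage ionic sequence; it sets out from 23 and comes back at 26. The furan is opened by bromonium-mediated oxidation (NBS, NaHCO3, THF/H2O, −20 °C) to enedione 25, which is isolated. Ring C is then closed in a separate operation under Lewis-acid catalysis (Dy(OTf)3, MeCN, rt), as a conrotatory closure of the hydroxypentadienyl cation. This is the mode by which Piancatelli rearrangements place the hydroxyl and the neighbouring substituent trans. Unwanted ring C isomers are returned to 25 with Et3N and closed again.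

Step 7. The C8=C8a double bond may migrate on the palladium surface to the tetrasubstituted C1=C8a position before hydrogen is added, which would erase the C1 stereocentre and stall the reduction, or hydrogen may add from the β face to give the cis-fused ketone. The fallback uses dissolving-metal reduction; it sets out from 11 and comes back at 12. Li in NH3/THF at −78 °C removes both bromine atoms and reduces the dienone by electron transfer. The dienyl anion should be protonated by ammonia at C8a from the α face (trans fusion). Quenching the dienolate with NH4Cl gives the β,γ-unsaturated ketone isopropyl (1R,2S,4aS,8aS)-1,2,4a-trimethyl-5-oxo-1,2,3,4,4a,5,6,8a-octahydronaphthalene-2-carboxylate F1. Its disubstituted C7=C8 alkene is hydrogenated with RhCl(PPh3)3/H2, which does not move double bonds, to give 12.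

**Further compounds**
F0 | step 16 | none | none
F1 | step 7 | isopropyl (1R,2S,4aS,8aS)-1,2,4a-trimethyl-5-oxo-1,2,3,4,4a,5,6,8a-octahydronaphthalene-2-carboxylate | CC(C)OC(=O)[C@@]1(C)CC[C@]2(C)C(=O)CC=C[C@H]2[C@H]1C
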